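**Remark on scope.** The route sets C3 and C2' under full control. It does not control C5: step 8 forms both C5 epimers, and the wanted one is separated after ring closure in step 9. The reason is structural and is given in the retrosynthesis.

## Analysis of the target

The target is a 3,3,5,5-tetrasubstituted 1,2-dioxolane (ring atoms O1–O2–C3–C4–C5). C3 carries a methyl group and the CH2CO2H arm; C5 carries a methyl group and a 2-methyl-12-phenyldodeca-9,11-dienyl chain (C1'–C12'). There are three stereocenters: C3 (R) and C5 (R), both fully substituted C–O–O carbons with the two methyl groups cis across the ring, and C2' (R), a methyl-bearing CH that sits 1,3 to C5 through the C1' methylene. The ring stereocenters carry no hydrogen, and their two carbon substituents (CH3 against CH2R) are almost equal in size, so steric substrate control is weak and C2' is too remote and flexible to relay anything to C5. Once the O–O bond exists, hydrogenation, low-valent metals, most organometallics, excess phosphine and tin-hydride radical chains are excluded, and a carbanion α to the carboxyl group would expel the peroxide by β-elimination. The (E,E)-1-phenyl-1,3-diene does not survive metal-hydride hydrogen-atom transfer, Lewis acids or ozone, so it has to be installed last. The feature the plan exploits is at C3: besides O2 and CH3 it bears an arm of exactly two carbons ending in an oxygenated carbon (CH2–CO2H), which is what a 2-methyl-2-alkyloxetane leaves when its quaternary carbon is attacked with inversion. C5 bears CH3 and two CH2 groups, which is what Markovnikov addition to a 1,1-disubstituted alkene leaves.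

## Retrosynthetic reasoning

**22 ⇒ 20 + 21.** The C9'=C10' bond of the diene is cut. The forward reaction is a Horner–Wadsworth–Emmons olefination of aldehyde 20 with the cinnamyl phosphonate 21, as the last step, because the diene would not survive the peroxide-forming steps. The olefination has to give the (E) alkene without base-induced opening of the ring.

**20 ⇒ 16.** Only oxidation levels change. The acid arm of 20 comes from the CH2CH2OH arm of 16 (through 17 and 18), and the aldehyde comes from the silyl ether (through 19). What is gained is that 16 carries on C3 the primary alcohol that an opened oxetane leaves behind.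

**16 ⇒ 15 (from 14), the key disconnection.** The O2–C3 bond is cut. In the forward direction the terminal oxygen of a tertiary C5 hydroperoxide opens a 2-methyl-2-alkyloxetane at its quaternary carbon (5-exo), so that the ring closes, C3 is set by inversion, and the two-carbon arm is released in one event. The cut is placed at C3 and not at C5 because only C3 has a substituent (the acid arm) that can end in an oxygen.

**14 ⇒ 13.** The O1–C5 bond is cut back to a 1,1-disubstituted alkene. The forward reaction is an aerobic cobalt/silane silylperoxidation, which puts the peroxide on the tertiary carbon and turns the CH2 terminus into the C5 methyl group, so both oxygens of the ring come from air. A stereospecific entry to C5 would need C5 inside a strained ether whose second carbon ends as a carbinol; the candidates are C4, C1' and the methyl carbon, and none of them may keep an oxygen. C5 is therefore formed without control and the epimers are separated right after ring closure.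

**13 ⇒ 12 ⇒ 10 + 6 (through 11).** The alkene comes from ketone 12 by methylenation. The C5–C1' bond is cut to the Weinreb amide 10 and the Grignard reagent 11 made from bromide 6. This joins the two stereochemically defined halves in one step and leaves the oxetane untouched.

**10 ⇒ 7.** (R)-Mevalonolactone 7 maps onto C5(=O)–C4H2–C3(CH3)(O)–CH2–CH2–O atom for atom. Aminolysis (8), tosylation of the primary alcohol (9) and Williamson closure give 10 with the C3–O bond intact, so C3 is bought.

**6 ⇒ 2 + 4 ⇒ 1 and 3.** The C3'–C4' bond is cut to the Grignard reagent 5 (from silyl ether 2, from 1) and the triflate 4 of (2R)-3-bromo-2-methylpropan-1-ol 3. C2' is bought, and the bromide of 3 is kept as the handle for 11.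

## Alternatives that were turned down

**Alternative 1:** (the textbook route) Disconnection of O2–C3 by a 5-exo peroxy-Michael addition. A tertiary C5 hydroperoxide tethered to a β-methyl enoate, A1, would be made by the same cobalt/silane peroxidation of a skipped dienoate and cyclised with an amine base; saponification gives the acid arm directly. It was turned down because neither quaternary centre is controlled. C5 comes from the same planar radical as here, and C3 is formed by reversible conjugate addition to a β,β-disubstituted acceptor whose faces differ only by CH3 against CH2R at C5. Four diastereomers are expected instead of two, and C3 stays labile (retro-Michael through the ester enolate) in every later basic step.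

**Alternative 2:** Disconnection of the C3–CH2 bond of the acid arm through a peroxycarbenium ion. The chain methyl ketone A2 would be taken to an enantioenriched 2,2,4-trisubstituted oxetane, opened at C5 by acid-promoted perhydrolysis (inversion), and closed to the 3-methoxy-1,2-dioxolane A3. A3 would be ionised with a Lewis acid and trapped with a silyl ketene acetal. It was turned down because the nucleophile adds to the planar C3 cation anti to the larger C5 substituent. The margin (CH3 against CH2R) is small and points to the arm trans to the chain, which is the C3 epimer of the target. The oxetane also costs about six linear steps from A2.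

**Alternative 3:** Disconnection of C4–C5 and O2–C3 at once by a [3+2] annulation. The silylperoxy ketal A4 of ketone A2 would be ionised with a Lewis acid in the presence of a 1,1-disubstituted alkene that carries the two-carbon arm as a silyl ether. The alkene attacks C5 and the silylperoxy oxygen closes on the tertiary cation at C3. It is the shortest on paper, but C5 arises from a planar peroxycarbenium ion and C3 from a freely rotating open-chain cation. Nothing controls either centre, proton loss from the cation competes, and up to four diastereomers are expected.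

Key step: step 9

**Assumptions.** Compounds 1, 3, 7 (the natural R enantiomer) and 21 are taken as commercial. Locants: ring O1, O2, C3 (acid side), C4, C5; chain C1'–C12'. All steps run under argon with dry solvents unless water is named.

## Route

Step 1
Reactants: 1 6-bromohexan-1-ol
Product: 2 [(6-bromohexyl)oxy](tert-butyl)diphenylsilane
Conditions: TBDPSCl, imidazole, CH2Cl2, 0 °C → rt
Reagents that add atoms: tert-butyl(chloro)diphenylsilane, CC(C)(C)[Si](Cl)(c1ccccc1)c1ccccc1
Why: Routine silylation of a primary alcohol. The TBDPS ether should survive both Grignard formations, the Wittig base, Co/O2/silane, catalytic TMSOTf and TEMPO oxidation, and still come off with HF·pyridine in step 11.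

Step 2
Reactants: 3 (2R)-3-bromo-2-methylpropan-1-ol
Product: 4 (2R)-3-bromo-2-methylpropyl trifluoromethanesulfonate
Conditions: Tf2O, 2,6-lutidine, CH2Cl2, −78 °C; used crude
Reagents that add atoms: trifluoromethanesulfonic anhydride, O=S(=O)(OS(=O)(=O)C(F)(F)F)C(F)(F)F
Why: Sulfonylation at oxygen only, so the stereocenter (the future C2') is not touched. The triflate should react far faster than the primary bromide of the same molecule in the coupling that follows.

Step 3
Reactants: 2 [(6-bromohexyl)oxy](tert-butyl)diphenylsilane; 4 (2R)-3-bromo-2-methylpropyl trifluoromethanesulfonate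
Product: 6 tert-butyl{[(8R)-9-bromo-8-methylnonyl]oxy}diphenylsilane, via Grignard reagent 5 (not isolated)
Conditions: Mg, THF, 40 °C (2 → 5); then 4, CuBr·SMe2 (5 mol %), THF, −78 → −20 °C
Reagents that add atoms: none
Why: Copper-catalysed sp3–sp3 coupling of a primary alkyl Grignard reagent with a primary alkyl triflate (Kochi-type) forms C3'–C4'. The β-branched bromide should be much slower than the triflate at low temperature and is kept for step 6; the (R) centre is one carbon away from the reacting CH2 and is not affected.

Step 4
Reactants: 7 (R)-mevalonolactone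
Product: 8 (3R)-3,5-dihydroxy-N-methoxy-N,3-dimethylpentanamide
Conditions: MeNH(OMe)·HCl, i-PrMgCl, THF, −20 → 0 °C; aq NH4Cl; used at once
Reagents that add atoms: N,O-dimethylhydroxylamine hydrochloride, CNOC.Cl
Why: Weinreb aminolysis of the δ-lactone by the magnesium amide formed in the flask. The tertiary C–O bond (the future leaving group at C3) is not involved, and the primary alcohol set free is the handle for oxetane closure.

Step 5
Reactants: 8 (3R)-3,5-dihydroxy-N-methoxy-N,3-dimethylpentanamide
Product: 10 N-methoxy-N-methyl-2-[(2R)-2-methyloxetan-2-yl]acetamide, via monotosylate 9 (not isolated)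
Conditions: TsCl, Et3N, DMAP (cat.), CH2Cl2, 0 °C; then KOtBu, THF, 0 °C → rt
Reagents that add atoms: none
Why: Tosylation of the primary hydroxyl in preference to the tertiary one, then intramolecular Williamson etherification (4-exo-tet) by the tertiary alkoxide. The C–O bond at the stereocenter is retained, so the (R) centre of 7 passes into the oxetane unchanged.

Step 6
Reactants: 6 tert-butyl{[(8R)-9-bromo-8-methylnonyl]oxy}diphenylsilane; 10 N-methoxy-N-methyl-2-[(2R)-2-methyloxetan-2-yl]acetamide
Product: 12 (4R)-11-[(tert-butyldiphenylsilyl)oxy]-4-methyl-1-[(2R)-2-methyloxetan-2-yl]undecan-2-one, via Grignard reagent 11 (not isolated)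
Conditions: Mg, THF, 40 °C (6 → 11); then 10, THF, −20 → 0 °C; aq NH4Cl
Reagents that add atoms: none
Why: Weinreb ketone synthesis forms the C5–C1' bond; the chelated tetrahedral intermediate stops over-addition. An oxetane is inert to a Grignard reagent at 0 °C or below without a Lewis acid.

Step 7
Reactants: 12 (4R)-11-[(tert-butyldiphenylsilyl)oxy]-4-methyl-1-[(2R)-2-methyloxetan-2-yl]undecan-2-one
Product: 13 tert-butyl{[(8R)-8-methyl-10-{[(2S)-2-methyloxetan-2-yl]methyl}undec-10-en-1-yl]oxy}diphenylsilane
Conditions: Ph3PCH3Br, KOtBu, THF, 0 °C
Reagents that add atoms: methyltriphenylphosphonium bromide, C[P+](c1ccccc1)(c1ccccc1)c1ccccc1.[Br-]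
Why: Wittig methylenation of an unhindered dialkyl ketone; ylide addition should outrun enolisation towards C4, which would open the β-oxetane by E1cB (dimethyltitanocene is the non-basic option). The new CH2 becomes the C5 methyl group; the oxetane descriptor changes from R to S by CIP priority only.

Step 8
Reactants: 13 tert-butyl{[(8R)-8-methyl-10-{[(2S)-2-methyloxetan-2-yl]methyl}undec-10-en-1-yl]oxy}diphenylsilane
Product: 14 tert-butyl{[(8R,10RS)-8-methyl-10-{[(2R)-2-methyloxetan-2-yl]methyl}-10-[(triethylsilyl)peroxy]undecyl]oxy}diphenylsilane
Conditions: Co(thd)2 (10 mol %), Et3SiH, O2 (1 atm), ClCH2CH2Cl, rt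
Reagents that add atoms: dioxygen, O=O; triethylsilane, CC[SiH](CC)CC
Why: Isayama–Mukaiyama silylperoxidation: cobalt hydride transfers H to the CH2 terminus, the tertiary C5 radical is trapped by O2 and the peroxyl is silylated, which forms the C5–O1 bond and the C5 methyl group. The radical is planar and flanked by two CH2 groups, so no facial preference is expected and both C10 epimers should form in similar amounts and go on together.

Step 9
Reactants: 14 tert-butyl{[(8R,10RS)-8-methyl-10-{[(2R)-2-methyloxetan-2-yl]methyl}-10-[(triethylsilyl)peroxy]undecyl]oxy}diphenylsilane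
Product: 16 2-[(3S,5R)-5-{(2R)-9-[(tert-butyldiphenylsilyl)oxy]-2-methylnonyl}-3,5-dimethyl-1,2-dioxolan-3-yl]ethan-1-ol, via hydroperoxide 15 (not isolated)
Conditions: TBAF, AcOH, THF, 0 °C, 10 min; aqueous wash; crude 15, TMSOTf (0.2 equiv), CH2Cl2, −40 → 0 °C; chromatographic removal of the C5 epimer
Reagents that add atoms: none
Why: Fluoride takes the silyl group off the peroxide to give hydroperoxide 15; catalytic TMSOTf then activates the oxetane oxygen, and the terminal peroxide oxygen attacks the quaternary oxetane carbon from the face opposite its C–O bond, so that O2–C3 forms and the CH2CH2OH arm is released in the same event. The closest known reaction types are the intramolecular 5-exo opening of oxetanes by hydroperoxides and the acid-promoted perhydrolysis of 2,2-disubstituted oxetanes at the tertiary carbon, both with inversion. The dioxolane closes in the 5-exo-tet mode; attack at the primary oxetane carbon would be 7-endo, and the tertiary carbon is also the electronically preferred site, so ring size and regiochemistry agree. C3 is set by inversion of the (R) oxetane centre bought with 7, which gives the target geometry (S in 16 by CIP priority, R once the arm is the acid). C5 is not touched here: both epimers from step 8 should cyclise, and the cis-dimethyl isomer 16 is separated from its C5 epimer at this stage (or, if they co-elute, after step 10). The selectivity the step needs is SN2-like substitution ahead of ionisation to a free tertiary cation; the five-membered intramolecular transition state, the low temperature, the sub-stoichiometric Lewis acid and the non-polar solvent are what secure it.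

Step 10
Reactants: 16 2-[(3S,5R)-5-{(2R)-9-[(tert-butyldiphenylsilyl)oxy]-2-methylnonyl}-3,5-dimethyl-1,2-dioxolan-3-yl]ethan-1-ol
Product: 18 2-[(3R,5R)-5-{(2R)-9-[(tert-butyldiphenylsilyl)oxy]-2-methylnonyl}-3,5-dimethyl-1,2-dioxolan-3-yl]acetic acid, via aldehyde 17 (not isolated)
Conditions: TEMPO (20 mol %), PhI(OAc)2 (2.2 equiv), MeCN/pH 7 buffer, rt
Reagents that add atoms: water, O
Why: Oxoammonium oxidation of the primary alcohol through aldehyde 17 and its hydrate to the acid. The near-neutral medium should avoid β-elimination of the peroxide from the β-peroxy aldehyde, and the O–O bond and the silyl ether are inert to it.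

Step 11
Reactants: 18 2-[(3R,5R)-5-{(2R)-9-[(tert-butyldiphenylsilyl)oxy]-2-methylnonyl}-3,5-dimethyl-1,2-dioxolan-3-yl]acetic acid
Product: 19 2-[(3R,5R)-5-[(2R)-9-hydroxy-2-methylnonyl]-3,5-dimethyl-1,2-dioxolan-3-yl]acetic acid
Conditions: HF·pyridine, THF/pyridine, 0 °C → rt
Reagents that add atoms: none
Why: Fluoride cleavage of the primary TBDPS ether under acidic, non-reducing conditions that should leave the tetrasubstituted dioxolane and the acid untouched.

Step 12
Reactants: 19 2-[(3R,5R)-5-[(2R)-9-hydroxy-2-methylnonyl]-3,5-dimethyl-1,2-dioxolan-3-yl]acetic acid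
Product: 20 2-[(3R,5R)-3,5-dimethyl-5-[(2R)-2-methyl-9-oxononyl]-1,2-dioxolan-3-yl]acetic acid
Conditions: Dess–Martin periodinane, NaHCO3, CH2Cl2, 0 °C → rt
Reagents that add atoms: none
Why: Dess–Martin oxidation stops at the aldehyde, tolerates the buffered carboxylic acid and does not reduce or open the peroxide.

Step 13
Reactants: 20 2-[(3R,5R)-3,5-dimethyl-5-[(2R)-2-methyl-9-oxononyl]-1,2-dioxolan-3-yl]acetic acid; 21 diethyl [(2E)-3-phenylprop-2-en-1-yl]phosphonate
Product: 22 2-[(3R,5R)-3,5-dimethyl-5-[(2R,9E,11E)-2-methyl-12-phenyldodeca-9,11-dien-1-yl]-1,2-dioxolan-3-yl]acetic acid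
Conditions: 21 (1.5 equiv), LiHMDS (2.5 equiv), THF, −78 °C; then 20, −78 → 0 °C; dilute HCl
Reagents that add atoms: none
Why: Horner–Wadsworth–Emmons olefination with the allylic phosphonate anion should form C9'=C10' as the (E) alkene while the cinnamyl double bond stays (E). The substrate reacts as its lithium carboxylate, which the phosphonate anion cannot deprotonate at the α-carbon, so the peroxide should not be opened by β-elimination.

## Compound list

1 | 6-bromohexan-1-ol | OCCCCCCBr | starting material
2 | [(6-bromohexyl)oxy](tert-butyl)diphenylsilane | CC(C)(C)[Si](c1ccccc1)(c1ccccc1)OCCCCCCBr | intermediate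
3 | (2R)-3-bromo-2-methylpropan-1-ol | OC[C@@H](C)CBr | starting material
4 | (2R)-3-bromo-2-methylpropyl trifluoromethanesulfonate | O=S(=O)(OC[C@@H](C)CBr)C(F)(F)F | intermediate
5 | {6-[(tert-butyldiphenylsilyl)oxy]hexyl}magnesium bromide | CC(C)(C)[Si](c1ccccc1)(c1ccccc1)OCCCCCC[Mg]Br | intermediate
6 | tert-butyl{[(8R)-9-bromo-8-methylnonyl]oxy}diphenylsilane | CC(C)(C)[Si](c1ccccc1)(c1ccccc1)OCCCCCCC[C@@H](C)CBr | intermediate
7 | (R)-mevalonolactone, (4R)-4-hydroxy-4-methyloxan-2-one | C[C@@]1(O)CCOC(=O)C1 | starting material
8 | (3R)-3,5-dihydroxy-N-methoxy-N,3-dimethylpentanamide | CON(C)C(=O)C[C@](C)(O)CCO | intermediate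
9 | (3R)-3-hydroxy-5-[methoxy(methyl)amino]-3-methyl-5-oxopentyl 4-methylbenzenesulfonate | CON(C)C(=O)C[C@](C)(O)CCOS(=O)(=O)c1ccc(C)cc1 | intermediate
10 | N-methoxy-N-methyl-2-[(2R)-2-methyloxetan-2-yl]acetamide | CON(C)C(=O)C[C@]1(C)OCC1 | intermediate
11 | {(2R)-9-[(tert-butyldiphenylsilyl)oxy]-2-methylnonyl}magnesium bromide | CC(C)(C)[Si](c1ccccc1)(c1ccccc1)OCCCCCCC[C@@H](C)C[Mg]Br | intermediate
12 | (4R)-11-[(tert-butyldiphenylsilyl)oxy]-4-methyl-1-[(2R)-2-methyloxetan-2-yl]undecan-2-one | C[C@H](CCCCCCCO[Si](c1ccccc1)(c1ccccc1)C(C)(C)C)CC(=O)C[C@]1(C)OCC1 | intermediate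
13 | tert-butyl{[(8R)-8-methyl-10-{[(2S)-2-methyloxetan-2-yl]methyl}undec-10-en-1-yl]oxy}diphenylsilane | C[C@H](CCCCCCCO[Si](c1ccccc1)(c1ccccc1)C(C)(C)C)CC(=C)C[C@]1(C)OCC1 | intermediate
14 | tert-butyl{[(8R,10RS)-8-methyl-10-{[(2R)-2-methyloxetan-2-yl]methyl}-10-[(triethylsilyl)peroxy]undecyl]oxy}diphenylsilane (both C10 epimers) | C[C@H](CCCCCCCO[Si](c1ccccc1)(c1ccccc1)C(C)(C)C)CC(C)(OO[Si](CC)(CC)CC)C[C@]1(C)OCC1 | intermediate
15 | tert-butyl{[(8R,10RS)-10-hydroperoxy-8-methyl-10-{[(2R)-2-methyloxetan-2-yl]methyl}undecyl]oxy}diphenylsilane (both C10 epimers) | C[C@H](CCCCCCCO[Si](c1ccccc1)(c1ccccc1)C(C)(C)C)CC(C)(OO)C[C@]1(C)OCC1 | intermediate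
16 | 2-[(3S,5R)-5-{(2R)-9-[(tert-butyldiphenylsilyl)oxy]-2-methylnonyl}-3,5-dimethyl-1,2-dioxolan-3-yl]ethan-1-ol | C[C@H](CCCCCCCO[Si](c1ccccc1)(c1ccccc1)C(C)(C)C)C[C@]1(C)C[C@](C)(CCO)OO1 | intermediate
17 | 2-[(3R,5R)-5-{(2R)-9-[(tert-butyldiphenylsilyl)oxy]-2-methylnonyl}-3,5-dimethyl-1,2-dioxolan-3-yl]acetaldehyde | C[C@H](CCCCCCCO[Si](c1ccccc1)(c1ccccc1)C(C)(C)C)C[C@]1(C)C[C@](C)(CC=O)OO1 | intermediate
18 | 2-[(3R,5R)-5-{(2R)-9-[(tert-butyldiphenylsilyl)oxy]-2-methylnonyl}-3,5-dimethyl-1,2-dioxolan-3-yl]acetic acid | C[C@H](CCCCCCCO[Si](c1ccccc1)(c1ccccc1)C(C)(C)C)C[C@]1(C)C[C@](C)(CC(=O)O)OO1 | intermediate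
19 | 2-[(3R,5R)-5-[(2R)-9-hydroxy-2-methylnonyl]-3,5-dimethyl-1,2-dioxolan-3-yl]acetic acid | C[C@H](CCCCCCCO)C[C@]1(C)C[C@](C)(CC(=O)O)OO1 | intermediate
20 | 2-[(3R,5R)-3,5-dimethyl-5-[(2R)-2-methyl-9-oxononyl]-1,2-dioxolan-3-yl]acetic acid | C[C@H](CCCCCCC=O)C[C@]1(C)C[C@](C)(CC(=O)O)OO1 | intermediate
21 | diethyl [(2E)-3-phenylprop-2-en-1-yl]phosphonate | CCOP(=O)(C/C=C/c1ccccc1)OCC | starting material
22 | 2-[(3R,5R)-3,5-dimethyl-5-[(2R,9E,11E)-2-methyl-12-phenyldodeca-9,11-dien-1-yl]-1,2-dioxolan-3-yl]acetic acid | C[C@H](CCCCCC/C=C/C=C/c1ccccc1)C[C@]1(C)C[C@](C)(CC(=O)O)OO1 | target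

## Step count and weak points

Total steps: 13. Longest linear sequence: 10 steps (for example steps 2, 3, 6–13 from 3, or steps 4, 5, 6–13 from 7).

**Step 9 (key step).** The most likely failure is ionisation of the activated oxetane to a free tertiary cation before the peroxide oxygen has bonded. That would erode the inversion at C3 and open E1 elimination to homoallylic alcohols; acid-induced Hock-type fragmentation of the tertiary hydroperoxide is a second drain. The fallback reverses the order of the two C–O bond formations and sets out from 13. Intermolecular perhydrolysis of the oxetane with anhydrous ethereal hydrogen peroxide and catalytic TMSOTf at low temperature (inversion at the quaternary carbon) should give (3R,7R)-14-[(tert-butyldiphenylsilyl)oxy]-3-hydroperoxy-3,7-dimethyl-5-methylidenetetradecan-1-ol F1. Cycloperoxymercuration with mercury(II) acetate then closes the ring onto the 1,1-disubstituted alkene (5-exo, Markovnikov) to the organomercurial ({(3RS,5S)-5-(2-hydroxyethyl)-5-methyl-3-{(2R)-9-[(tert-butyldiphenylsilyl)oxy]-2-methylnonyl}-1,2-dioxolan-3-yl}methyl)mercury(II) acetate F2. Alkaline borohydride demercuration comes back to the route at 16, again together with its C5 epimer.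

**Step 8.** The capture of the planar C5 radical by dioxygen has no facial preference, so half of the material is expected to carry the wrong C5 configuration; this is inherent and not a matter of optimisation. Reduction of the peroxide to the tertiary alcohol and cobalt-promoted early opening of the oxetane may add to the loss. The fallback replaces the radical by an ionic entry to the same hydroperoxide and sets out from 13. Hydroperoxymercuration with hydrogen peroxide and mercury(II) acetate should give acetoxy{(2RS,4R)-11-[(tert-butyldiphenylsilyl)oxy]-2-hydroperoxy-4-methyl-2-{[(2R)-2-methyloxetan-2-yl]methyl}undecyl}mercury F3, and alkaline borohydride demercuration comes back to the route at 15. This removes the cobalt-related side reactions but does not cure the missing face selectivity.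

**Step 5.** Under the alkoxide base the tertiary β-alkoxy amide may fragment by retro-aldol cleavage, the product may open by β-elimination through the amide enolate, or 8 may relactonise before tosylation. The fallback moves oxetane formation to a stage without a carbonyl group and sets out from 7 and 11. Single addition of 11 to the lactone (after deprotonation of the tertiary hydroxyl with isopropylmagnesium chloride) should give (3R,7R)-14-[(tert-butyldiphenylsilyl)oxy]-1,3-dihydroxy-3,7-dimethyltetradecan-5-one F4, which exists largely as its cyclic hemiketal. Methylenation should give (3S,7R)-14-[(tert-butyldiphenylsilyl)oxy]-3,7-dimethyl-5-methylidenetetradecane-1,3-diol F5, and primary tosylation with alkoxide closure comes back to the route at 13.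

**Step 13.** Incomplete (E) selectivity at the new C9'=C10' bond would give diene isomers that are hard to separate, and excess base could attack the β-peroxy carboxylate. The fallback forms the other double bond of the diene last and sets out from 20. A Wittig reaction with the stabilised formylmethylene ylide should give the (E)-enal 2-[(3R,5R)-3,5-dimethyl-5-[(2R,9E)-2-methyl-11-oxoundec-9-en-1-yl]-1,2-dioxolan-3-yl]acetic acid F6. A Horner–Wadsworth–Emmons reaction of F6 with diethyl benzylphosphonate, which is reliably (E)-selective for aryl-stabilised phosphonates, comes back to the route at 22.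

## Further compounds

F1 | step 9 | (3R,7R)-14-[(tert-butyldiphenylsilyl)oxy]-3-hydroperoxy-3,7-dimethyl-5-methylidenetetradecan-1-ol | C[C@H](CCCCCCCO[Si](c1ccccc1)(c1ccccc1)C(C)(C)C)CC(=C)C[C@](C)(CCO)OO
F2 | step 9 | ({(3RS,5S)-5-(2-hydroxyethyl)-5-methyl-3-{(2R)-9-[(tert-butyldiphenylsilyl)oxy]-2-methylnonyl}-1,2-dioxolan-3-yl}methyl)mercury(II) acetate | C[C@H](CCCCCCCO[Si](c1ccccc1)(c1ccccc1)C(C)(C)C)CC1(C[Hg]OC(C)=O)C[C@](C)(CCO)OO1
F3 | step 8 | acetoxy{(2RS,4R)-11-[(tert-butyldiphenylsilyl)oxy]-2-hydroperoxy-4-methyl-2-{[(2R)-2-methyloxetan-2-yl]methyl}undecyl}mercury | C[C@H](CCCCCCCO[Si](c1ccccc1)(c1ccccc1)C(C)(C)C)CC(C[Hg]OC(C)=O)(OO)C[C@]1(C)OCC1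
F4 | step 5 | (3R,7R)-14-[(tert-butyldiphenylsilyl)oxy]-1,3-dihydroxy-3,7-dimethyltetradecan-5-one | C[C@H](CCCCCCCO[Si](c1ccccc1)(c1ccccc1)C(C)(C)C)CC(=O)C[C@](C)(O)CCO
F5 | step 5 | (3S,7R)-14-[(tert-butyldiphenylsilyl)oxy]-3,7-dimethyl-5-methylidenetetradecane-1,3-diol | C[C@H](CCCCCCCO[Si](c1ccccc1)(c1ccccc1)C(C)(C)C)CC(=C)C[C@](C)(O)CCO
F6 | step 13 | 2-[(3R,5R)-3,5-dimethyl-5-[(2R,9E)-2-methyl-11-oxoundec-9-en-1-yl]-1,2-dioxolan-3-yl]acetic acid | C[C@H](CCCCCC/C=C/C=O)C[C@]1(C)C[C@](C)(CC(=O)O)OO1
A1 | alternative 1 | methyl (2E,5RS,7R)-14-[(tert-butyldiphenylsilyl)oxy]-5-hydroperoxy-3,5,7-trimethyltetradec-2-enoate | C[C@H](CCCCCCCO[Si](c1ccccc1)(c1ccccc1)C(C)(C)C)CC(C)(OO)C/C(C)=C/C(=O)OC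
A2 | alternative 2 | (4R)-11-[(tert-butyldiphenylsilyl)oxy]-4-methylundecan-2-one | C[C@H](CCCCCCCO[Si](c1ccccc1)(c1ccccc1)C(C)(C)C)CC(C)=O
A3 | alternative 2 | tert-butyl{[(8R)-9-[(3R,5RS)-5-methoxy-3,5-dimethyl-1,2-dioxolan-3-yl]-8-methylnonyl]oxy}diphenylsilane | C[C@H](CCCCCCCO[Si](c1ccccc1)(c1ccccc1)C(C)(C)C)C[C@]1(C)CC(C)(OC)OO1
A4 | alternative 3 | tert-butyl{[(8R,10RS)-10-methoxy-8-methyl-10-[(triethylsilyl)peroxy]undecyl]oxy}diphenylsilane | C[C@H](CCCCCCCO[Si](c1ccccc1)(c1ccccc1)C(C)(C)C)CC(C)(OC)OO[Si](CC)(CC)CC
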